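**Assumptions.** (a) β-Eudesmol is bought as a natural product. It has the same decalin and the same C5, C7 and C10 configurations as the target; the only difference is the exocyclic 4(15)-alkene. (b) The C4 stereocentre is set by α-face capture of a C4 tertiary cation-like intermediate. The β-face is shielded by the axial C14 methyl, which is 1,3-diaxial to C4. This gives the 4α-aryloxy, 4β-methyl (4R) configuration of the target.

## Retrosynthesis
1. The two aryl-allyl groups come last, by double Pd-catalysed Stille allylation of the corresponding dibromide.
2. The diaryl ether C–O bond forms by metal-free arylation of the less hindered OH of a 3-alkoxycatechol with a (4-bromophenyl)(mesityl)iodonium salt.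
3. The hindered tertiary C4–O ether is made by Markovnikov hydroaryloxylation of β-eudesmol's exocyclic alkene with a phenol that carries a temporary catechol carbonate. This is the key new step, and it sets C4.
4. No carbocycle is built. The decalin is already present in β-eudesmol, and the arene is commercial. The only ring formed is the temporary cyclic carbonate, made in step 2 and opened in step 4.

## Route

**Step 1**
Reactants: 1 (5-bromo-1,2,3-trimethoxybenzene)
Product: 2 (5-bromobenzene-1,2,3-triol)
Conditions: BBr3 (4.5 equiv), CH2Cl2, −78 °C → rt, 12 h; then MeOH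
Reagents that add atoms: none
Why: BBr3 O-demethylation cleaves all three aryl methyl ethers and leaves the Ar–Br bond intact. The product is symmetric, so the next step can give only one mono-carbonate.

**Step 2**
Reactants: 2 (5-bromopyrogallol); 3 (1,1'-carbonyldiimidazole)
Product: 4 (6-bromo-4-hydroxy-1,3-benzodioxol-2-one)
Conditions: CDI (1.0 equiv), THF, 60 °C, 4 h
Reagents that add atoms: CDI, O=C(n1ccnc1)n1ccnc1 (supplies the carbonyl)
Why: Cyclic-carbonate formation across two vicinal phenols. The C2-symmetric triol gives a single regioisomer, which masks the central OH and one flanking OH and leaves one flanking OH free. The electron-poor phenol is less prone to oxidation or C-alkylation in step 3.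

**Step 3**
Reactants: 5 (β-eudesmol); 4 (phenol, 2.5 equiv)
Product: 6 (4α-aryloxy-eudesman-11-ol carbonate)
Conditions: Co(II)-salen (5 mol%), N-fluoro-2,4,6-trimethylpyridinium triflate (2 equiv), PhSiH3 (1.5 equiv), PhCF3, 0 °C → rt, 12 h
Reagents that add atoms: none (PhSiH3 supplies only H)
Why: Proposed new method: Co–H hydrogen-atom transfer to the exocyclic 1,1-disubstituted alkene gives the tertiary C4 radical (C15 becomes CH3, Markovnikov). Oxidation by the N-fluoropyridinium gives an alkyl-Co(IV)/cation-like species that the phenol O–H captures intermolecularly, on the α-face because the β-face is blocked by axial C14, so C4 becomes 4α-OAr/4β-CH3. The closest known reaction is Shigehisa-type Co-salen radical-polar-crossover hydroalkoxylation, which has been shown intramolecularly and with alcohols. Here it is extended to an intermolecular reaction with a hindered, polyoxygenated phenol on an unactivated terpene alkene, forming a tertiary alkyl aryl ether under non-acidic conditions. C5, C7 and C10 are untouched.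

**Step 4**
Reactants: 6
Product: 7 (catechol: 5-bromo-3-alkoxy-benzene-1,2-diol)
Conditions: K2CO3 (3 equiv), MeOH/THF, rt, 2 h
Reagents that add atoms: none (MeOH leaves as dimethyl carbonate)
Why: Base methanolysis of the cyclic aryl carbonate. The tertiary ether, tertiary alcohol and Ar–Br are inert to these conditions, and no stereocentre is affected.

**Step 5**
Reactants: 8 (1-bromo-4-iodobenzene); 9 (mesitylene)
Product: 10 ((4-bromophenyl)(mesityl)iodonium triflate)
Conditions: mCPBA (1.2 equiv), TfOH (3 equiv), CH2Cl2, 0 °C → rt, 2 h (mesitylene added after oxidation)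
Reagents that add atoms: TfOH, OS(=O)(=O)C(F)(F)F (supplies the triflate counter-anion)
Why: One-pot oxidation of the aryl iodide to I(III), followed by electrophilic aromatic substitution on mesitylene. This is the standard diaryliodonium synthesis, and mesityl serves as the non-transferring dummy aryl group.

**Step 6**
Reactants: 7 (catechol); 10 (iodonium salt)
Product: 11 (diaryl ether dibromide)
Conditions: Cs2CO3 (1.1 equiv), toluene, 50 °C, 12 h
Reagents that add atoms: none (the 4-bromophenyl group comes from 10)
Why: Metal-free O-arylation with a diaryliodonium salt. The bulky I(III) reagent is expected to react at O-3, which is flanked only by H and OH. The central OH, flanked by OH and the tertiary ether, is shielded, so it is left free as in the target.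

**Step 7**
Reactants: 11; 12 (allyltributylstannane, 4 equiv)
Product: 13 (eudesobovatol A)
Conditions: Pd(PPh3)4 (10 mol%), LiCl (6 equiv), DMF, 100 °C, 12 h; KF work-up
Reagents that add atoms: allyltributylstannane, C=CC[Sn](CCCC)(CCCC)CCCC (supplies both allyl groups)
Why: Stille cross-coupling replaces both Ar–Br bonds with allyl groups under neutral conditions. The free phenol, the tertiary alcohol and the tertiary ether are tolerated, and all stereocentres are remote.

## Compound list
1 | 5-bromo-1,2,3-trimethoxybenzene | COc1cc(Br)cc(OC)c1OC | starting material
2 | 5-bromobenzene-1,2,3-triol | Oc1cc(Br)cc(O)c1O | intermediate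
3 | 1,1'-carbonyldiimidazole | O=C(n1ccnc1)n1ccnc1 | starting material
4 | 6-bromo-4-hydroxy-1,3-benzodioxol-2-one | O=C1Oc2cc(Br)cc(O)c2O1 | intermediate
5 | β-eudesmol, 2-[(2R,4aR,8aS)-4a-methyl-8-methylidenedecahydronaphthalen-2-yl]propan-2-ol | C=C3CCC[C@]4(C)CC[C@@H](C(C)(C)O)C[C@H]43 | starting material
6 | 6-bromo-4-{[(2R,4aR,8R,8aR)-2-(2-hydroxypropan-2-yl)-4a,8-dimethyldecahydronaphthalen-8-yl]oxy}-1,3-benzodioxol-2-one | O=C1Oc2cc(Br)cc(O[C@]3(C)CCC[C@]4(C)CC[C@@H](C(C)(C)O)C[C@H]43)c2O1 | intermediate
7 | 5-bromo-3-[(terpenyl)oxy]benzene-1,2-diol, terpenyl = (2R,4aR,8R,8aR)-2-(2-hydroxypropan-2-yl)-4a,8-dimethyldecahydronaphthalen-8-yl | Oc1cc(Br)cc(O[C@]2(C)CCC[C@]3(C)CC[C@@H](C(C)(C)O)C[C@H]32)c1O | intermediate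
8 | 1-bromo-4-iodobenzene | Brc1ccc(I)cc1 | starting material
9 | mesitylene | Cc1cc(C)cc(C)c1 | starting material
10 | (4-bromophenyl)(mesityl)iodonium triflate | Cc1cc(C)c([I+]c2ccc(Br)cc2)c(C)c1.[O-]S(=O)(=O)C(F)(F)F | intermediate
11 | 2-[(2R,4aR,8R,8aR)-8-[3-(4-bromophenoxy)-5-bromo-2-hydroxyphenoxy]-4a,8-dimethyldecahydronaphthalen-2-yl]propan-2-ol | Brc1ccc(Oc2cc(Br)cc(O[C@]3(C)CCC[C@]4(C)CC[C@@H](C(C)(C)O)C[C@H]43)c2O)cc1 | intermediate
12 | allyltributylstannane | C=CC[Sn](CCCC)(CCCC)CCCC | starting material
13 | eudesobovatol A | C=CCc1ccc(Oc2cc(CC=C)cc(O[C@]3(C)CCC[C@]4(C)CC[C@@H](C(C)(C)O)C[C@H]43)c2O)cc1 | target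

## Summary
Total steps: 7.
Longest linear sequence: 6 steps, from 1 via steps 1, 2, 3, 4, 6 and 7. This is 4 steps from β-eudesmol.

**Three steps most likely to fail**
1. **Step 3 (proposed new step).** Possible problems are low intermolecular conversion, C-alkylation or alkene isomerisation/elimination, and the wrong C4 epimer.
   Fallback (known chemistry): protect the 11-OH as its TES ether, then run a Tf2NH-catalysed cationic Markovnikov hydroaryloxylation of the alkene with phenol 4 in DCE at 0 °C, and remove TES with TBAF. This replaces the radical-polar-crossover pathway with an acid-catalysed cationic one.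
2. **Step 6 (O-3 versus central-OH regioselectivity).**
   Fallback: reorder the sequence. First arylate phenol 4 (Chan–Lam with 4-bromophenylboronic acid). Then open the carbonate regioselectively with 1 equiv NaOMe, so that the more acidic central phenoxide leaves and the flanking O carries the methyl carbonate. Silylate the central OH (TBS), and cleave the methyl carbonate with K2CO3/MeOH. Next run the step 3 hydroaryloxylation on this 2-OTBS phenol, and finish with TBAF and Stille allylation.
3. **Step 7 (double Stille allylation of an electron-rich, hindered dibromide).** Possible problems are protodebromination and allyl-to-propenyl isomerisation.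
   Fallback: reverse the polarity of the coupling. Convert the dibromide to the bis-Bpin by Miyaura borylation, then couple with allyl bromide under Pd catalysis.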